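## Retrosynthetic overview

1. Target 17 ⇐ deacetylation and global debenzylation of 15. The C-8–C-1(propyl) bond of 15 ⇐ Friedel–Crafts union of two molecules of one synthetic flavan: acetate 14, whose ring C is opened at O-1–C-2 under acetoxy participation, and alcohol 13, which attacks through C-8.
2. Ring C of 13 (O-1, C-2, C-3, C-4, C-4a, C-8a) ⇐ one-atom ring expansion of the dihydrofuran ring of the trans-2-aryl-3-(hydroxymethyl)-2,3-dihydrobenzofuran 10: ring-A carbon C-4a migrates from C-3 to the exocyclic CH2 (which becomes C-4) and the sulfonate oxygen returns to C-3.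
3. Enabling feature: C-4a is the ipso carbon of the phloroglucinol ring A, ortho to O-5 and O-1 and para to O-7, and lies β to the carbinol carbon C-3, with the C-4–C-4a bond anti to the C-3–O bond in the 2,3-trans ring C. It can therefore bridge C-3 and C-4 as a phenonium ion, so that a 3-(sulfonyloxymethyl)dihydrobenzofuran and the flavan-3-yl sulfonate share one cation.
4. 10 ⇐ reduction and C-3 epimerization of cis ester 8 ⇐ enantioselective intramolecular C–H insertion of aryldiazoacetate 7 (sets C-2) ⇐ 3,5-bis(benzyloxy)phenol 1, oxalyl chloride and 3,4-bis(benzyloxy)benzyl chloride 3.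
5. Ring order: ring A and both rings B are bought; the dihydrofuran ring is closed in step 4; ring C arises from it by expansion in step 7; ring C of the upper unit is opened again in step 10.

Key step: step 7

Assumption: the enantiomer of Rh2(PTTL)4 that gives the (2S) insertion product 8 is used in step 4.
Remark: atom numbers (O-1, C-2, C-3, C-4, C-4a, C-8, C-8a) are those of the flavan; the C-2 descriptor changes from S (8–11) to R (12–17) by priority only, without any change of geometry.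

## Route

Step 1
Reactants: 1 3,5-bis(benzyloxy)phenol
Product: 2 4,6-bis(benzyloxy)-1-benzofuran-2,3-dione
Conditions: (COCl)2, Et2O, 0 °C → rt, then reflux
Reagents that add atoms: oxalyl chloride, ClC(=O)C(=O)Cl
Why: O-acylation of the phenol followed by intramolecular Friedel–Crafts acylation at the ortho carbon, which is activated by two further alkoxy groups and is equivalent on either side, should place the two-carbon unit regiospecifically next to the future O-1.

Step 2
Reactants: 2 4,6-bis(benzyloxy)-1-benzofuran-2,3-dione; 3 3,4-bis(benzyloxy)benzyl chloride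
Product: 5 methyl 2-[2,4-bis(benzyloxy)-6-{[3,4-bis(benzyloxy)phenyl]methoxy}phenyl]-2-oxoacetate, via hydroxy keto ester 4 (not isolated)
Conditions: MeOH, rt; then K2CO3, NaI (cat.), DMF, 50 °C
Reagents that add atoms: methanol, CO
Why: methanolysis of the aryl lactone unmasks exactly one phenol (the future O-1), and Williamson etherification with the activated benzylic chloride 3 should trap it before relactonization.

Step 3
Reactants: 5 methyl 2-[2,4-bis(benzyloxy)-6-{[3,4-bis(benzyloxy)phenyl]methoxy}phenyl]-2-oxoacetate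
Product: 7 methyl 2-[2,4-bis(benzyloxy)-6-{[3,4-bis(benzyloxy)phenyl]methoxy}phenyl]-2-diazoacetate, via tosylhydrazone 6 (not isolated)
Conditions: TsNHNH2, MeOH, 60 °C; then DBU, CH2Cl2, rt
Reagents that add atoms: p-toluenesulfonyl hydrazide, Cc1ccc(cc1)S(=O)(=O)NN
Why: condensation of the activated keto group and base-induced loss of sulfinate (Bamford–Stevens-type) is the standard entry to hindered aryldiazoacetates.

Step 4
Reactants: 7 methyl 2-[2,4-bis(benzyloxy)-6-{[3,4-bis(benzyloxy)phenyl]methoxy}phenyl]-2-diazoacetate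
Product: 8 methyl (2S,3R)-4,6-bis(benzyloxy)-2-[3,4-bis(benzyloxy)phenyl]-2,3-dihydro-1-benzofuran-3-carboxylate (2,3-cis)
Conditions: Rh2(PTTL)4 [dirhodium tetrakis(N-phthaloyl-tert-leucinate)] (1 mol %, enantiomer giving the (2S) product), toluene, −60 °C
Reagents that add atoms: none
Why: intramolecular 1,5 C–H insertion of the rhodium carbenoid into the ortho benzylic ether closes the dihydrofuran ring; the 3,4-dialkoxybenzyl C–H bond is more hydridic than that of the plain benzyl ether on the other ortho oxygen and is expected to react preferentially, and the chiral carboxylate ligands set C-2 (and, kinetically, cis C-3).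

Step 5
Reactants: 8 methyl (2S,3R)-4,6-bis(benzyloxy)-2-[3,4-bis(benzyloxy)phenyl]-2,3-dihydro-1-benzofuran-3-carboxylate
Product: 9 methyl (2S,3S)-4,6-bis(benzyloxy)-2-[3,4-bis(benzyloxy)phenyl]-2,3-dihydro-1-benzofuran-3-carboxylate (2,3-trans)
Conditions: NaOMe (0.2 equiv), MeOH/THF, 0 °C → rt
Reagents that add atoms: none
Why: base epimerization through the ester enolate should convert the cis ester into the thermodynamically favoured trans isomer at C-3 while C-2 is untouched.

Step 6
Reactants: 9 methyl (2S,3S)-4,6-bis(benzyloxy)-2-[3,4-bis(benzyloxy)phenyl]-2,3-dihydro-1-benzofuran-3-carboxylate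
Product: 10 [(2S,3R)-4,6-bis(benzyloxy)-2-[3,4-bis(benzyloxy)phenyl]-2,3-dihydro-1-benzofuran-3-yl]methanol
Conditions: LiAlH4, THF, 0 °C
Reagents that add atoms: none
Why: hydride reduction of the ester gives the primary alcohol without touching either stereocentre.

Step 7
Reactants: 10 [(2S,3R)-4,6-bis(benzyloxy)-2-[3,4-bis(benzyloxy)phenyl]-2,3-dihydro-1-benzofuran-3-yl]methanol
Product: 12 (2R,3S)-5,7-bis(benzyloxy)-2-[3,4-bis(benzyloxy)phenyl]-3,4-dihydro-2H-chromen-3-yl 4-methylbenzenesulfonate (2,3-trans), via primary tosylate 11 (not isolated)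
Conditions: Ts2O, i-Pr2NEt, DMAP (cat.), ClCH2CH2Cl, 0 °C; then 50 °C
Reagents that add atoms: p-toluenesulfonic anhydride, Cc1ccc(cc1)S(=O)(=O)OS(=O)(=O)c1ccc(C)cc1
Why: Proposed new method: the primary tosylate 11 ionizes with participation of ring A, whose ipso carbon (the future C-4a) bridges C-3 and the exocyclic CH2 (the future C-4) in a phenonium tosylate ion pair; return of tosylate at CH2 only re-forms 11, whereas return at C-3 breaks the old C-3–aryl bond and leaves the aryl group on CH2, so that reversible ionization should drain 11 into 12, which is favoured by loss of the strain of the five-membered ring and by the change from a primary to a secondary C–O bond. The closest known reaction types are the Wagner–Meerwein 1,2-aryl shift of 2-arylalkyl arenesulfonates with ion-pair return and the thermodynamically controlled ring expansion of prolinol esters to 3-acyloxypiperidines through aziridinium ions. Ring C is not closed by a new ring bond: the five-membered ring of 11 grows by one atom through 1,2-migration of the C-3–C(aryl) bond to the exocyclic carbon. C-3 is controlled by the stereospecific anti opening of the bridged ion (inversion at C-3 with respect to the departing aryl bond), which turns the trans-(3R) centre of 11 into the (3S)-sulfonate trans to the untouched 2-aryl group. The step needs return at the secondary carbon to outrun proton loss from the ion and needs ring A to be the only neighbouring group that takes part; this is secured by the three oxygen atoms ortho and para to the migrating carbon, by the trans arrangement that keeps ring B away from the CH2 group, and by a chloride-free, weakly nucleophilic medium with a hindered base.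

Step 8
Reactants: 12 (2R,3S)-5,7-bis(benzyloxy)-2-[3,4-bis(benzyloxy)phenyl]-3,4-dihydro-2H-chromen-3-yl 4-methylbenzenesulfonate
Product: 13 (2R,3S)-5,7-bis(benzyloxy)-2-[3,4-bis(benzyloxy)phenyl]-3,4-dihydro-2H-chromen-3-ol (5,7,3',4'-tetra-O-benzyl-(+)-catechin)
Conditions: SmI2, pyrrolidine, H2O, THF, rt, a few minutes
Reagents that add atoms: none
Why: single-electron reduction of the arenesulfonate cleaves the S–O bond within minutes in a non-ionizing medium, so the C-3–O bond and its configuration are kept (reductive desulfonylation), solvolysis cannot compete and the benzyl ethers are untouched.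

Step 9
Reactants: 13 (2R,3S)-5,7-bis(benzyloxy)-2-[3,4-bis(benzyloxy)phenyl]-3,4-dihydro-2H-chromen-3-ol
Product: 14 (2R,3S)-5,7-bis(benzyloxy)-2-[3,4-bis(benzyloxy)phenyl]-3,4-dihydro-2H-chromen-3-yl acetate
Conditions: Ac2O, pyridine, DMAP (cat.), CH2Cl2, rt, carried out on one quarter of the batch
Reagents that add atoms: acetic anhydride, CC(=O)OC(C)=O
Why: acylation of the secondary alcohol installs the participating group that turns one flavan molecule into the electrophile.

Step 10
Reactants: 14 (2R,3S)-5,7-bis(benzyloxy)-2-[3,4-bis(benzyloxy)phenyl]-3,4-dihydro-2H-chromen-3-yl acetate; 13 (2R,3S)-5,7-bis(benzyloxy)-2-[3,4-bis(benzyloxy)phenyl]-3,4-dihydro-2H-chromen-3-ol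
Product: 15 (1S,2S)-1-[3,4-bis(benzyloxy)phenyl]-1-{(2R,3S)-5,7-bis(benzyloxy)-2-[3,4-bis(benzyloxy)phenyl]-3-hydroxy-3,4-dihydro-2H-chromen-8-yl}-3-[2,4-bis(benzyloxy)-6-hydroxyphenyl]propan-2-yl acetate
Conditions: TMSOTf (0.2 equiv), CH2Cl2, −40 → 0 °C, acetate added slowly to a threefold excess of the alcohol partner; aq. NaHCO3
Reagents that add atoms: none
Why: TMSOTf-promoted heterolysis of the benzylic O-1–C-2 bond of 14 is assisted by the anti-periplanar 3-acetoxy group (trans-1,3-dioxolan-2-ylium ion), and C-8 of 13, the most nucleophilic position of a benzylated flavan as in 4→8 procyanidin couplings, should open this ion at the benzylic carbon anti to the departing oxygen, so that two inversions leave the aryl group where O-1 was and set the (1S) diarylmethine centre (Friedel–Crafts alkylation with neighbouring-group participation, the acid-mediated pyran-ring opening of flavan-3-ols by phenolic carbon nucleophiles); the union is a net addition of the C-8–H bond of one molecule of 13 across the O-1–C-2 bond of one molecule of 14, and the alcohol partner, which has no participating group, is kept in excess to hold back oligomers and its surplus is recovered unchanged.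

Step 11
Reactants: 15 (1S,2S)-1-[3,4-bis(benzyloxy)phenyl]-1-{(2R,3S)-5,7-bis(benzyloxy)-2-[3,4-bis(benzyloxy)phenyl]-3-hydroxy-3,4-dihydro-2H-chromen-8-yl}-3-[2,4-bis(benzyloxy)-6-hydroxyphenyl]propan-2-yl acetate
Product: 16 (2R,3S)-5,7-bis(benzyloxy)-2-[3,4-bis(benzyloxy)phenyl]-8-{(1S,2S)-1-[3,4-bis(benzyloxy)phenyl]-3-[2,4-bis(benzyloxy)-6-hydroxyphenyl]-2-hydroxypropyl}-3,4-dihydro-2H-chromen-3-ol
Conditions: K2CO3 (cat.), MeOH/THF (degassed), rt
Reagents that add atoms: none
Why: Zemplén-type transesterification removes the acetate without touching any stereocentre or benzyl ether.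

Step 12
Reactants: 16 (2R,3S)-5,7-bis(benzyloxy)-2-[3,4-bis(benzyloxy)phenyl]-8-{(1S,2S)-1-[3,4-bis(benzyloxy)phenyl]-3-[2,4-bis(benzyloxy)-6-hydroxyphenyl]-2-hydroxypropyl}-3,4-dihydro-2H-chromen-3-ol
Product: 17 (2R,3S)-2-(3,4-dihydroxyphenyl)-8-[(1S,2S)-1-(3,4-dihydroxyphenyl)-2-hydroxy-3-(2,4,6-trihydroxyphenyl)propyl]-3,4-dihydro-2H-chromene-3,5,7-triol (CNP0175733.2)
Conditions: H2 (1 atm), Pd(OH)2/C, THF/MeOH/H2O, rt
Reagents that add atoms: none
Why: hydrogenolysis of the eight benzyl ethers under the mild conditions used for benzylated catechins and procyanidins should leave the benzylic O-1–C-2 bond, the diarylmethine C–C bonds and all four stereocentres intact.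

## Compound list

1 | 3,5-bis(benzyloxy)phenol | Oc1cc(OCc2ccccc2)cc(OCc2ccccc2)c1 | starting material
2 | 4,6-bis(benzyloxy)-1-benzofuran-2,3-dione | O=C1Oc2cc(OCc3ccccc3)cc(OCc3ccccc3)c2C1=O | intermediate
3 | 3,4-bis(benzyloxy)benzyl chloride | ClCc1ccc(OCc2ccccc2)c(OCc2ccccc2)c1 | starting material
4 | methyl 2-[2,4-bis(benzyloxy)-6-hydroxyphenyl]-2-oxoacetate | COC(=O)C(=O)c1c(O)cc(OCc2ccccc2)cc1OCc1ccccc1 | intermediate
5 | methyl 2-[2,4-bis(benzyloxy)-6-{[3,4-bis(benzyloxy)phenyl]methoxy}phenyl]-2-oxoacetate | COC(=O)C(=O)c1c(OCc2ccc(OCc3ccccc3)c(OCc3ccccc3)c2)cc(OCc2ccccc2)cc1OCc1ccccc1 | intermediate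
6 | p-toluenesulfonylhydrazone of 5 | COC(=O)C(=NNS(=O)(=O)c1ccc(C)cc1)c1c(OCc2ccc(OCc3ccccc3)c(OCc3ccccc3)c2)cc(OCc2ccccc2)cc1OCc1ccccc1 | intermediate
7 | methyl 2-[2,4-bis(benzyloxy)-6-{[3,4-bis(benzyloxy)phenyl]methoxy}phenyl]-2-diazoacetate | COC(=O)C(=[N+]=[N-])c1c(OCc2ccc(OCc3ccccc3)c(OCc3ccccc3)c2)cc(OCc2ccccc2)cc1OCc1ccccc1 | intermediate
8 | methyl (2S,3R)-4,6-bis(benzyloxy)-2-[3,4-bis(benzyloxy)phenyl]-2,3-dihydro-1-benzofuran-3-carboxylate (cis) | COC(=O)[C@@H]1c2c(OCc3ccccc3)cc(OCc3ccccc3)cc2O[C@@H]1c1ccc(OCc2ccccc2)c(OCc2ccccc2)c1 | intermediate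
9 | methyl (2S,3S)-4,6-bis(benzyloxy)-2-[3,4-bis(benzyloxy)phenyl]-2,3-dihydro-1-benzofuran-3-carboxylate (trans) | COC(=O)[C@H]1c2c(OCc3ccccc3)cc(OCc3ccccc3)cc2O[C@@H]1c1ccc(OCc2ccccc2)c(OCc2ccccc2)c1 | intermediate
10 | [(2S,3R)-4,6-bis(benzyloxy)-2-[3,4-bis(benzyloxy)phenyl]-2,3-dihydro-1-benzofuran-3-yl]methanol (trans) | OC[C@H]1c2c(OCc3ccccc3)cc(OCc3ccccc3)cc2O[C@@H]1c1ccc(OCc2ccccc2)c(OCc2ccccc2)c1 | intermediate
11 | [(2S,3R)-4,6-bis(benzyloxy)-2-[3,4-bis(benzyloxy)phenyl]-2,3-dihydro-1-benzofuran-3-yl]methyl 4-methylbenzenesulfonate | Cc1ccc(cc1)S(=O)(=O)OC[C@H]1c2c(OCc3ccccc3)cc(OCc3ccccc3)cc2O[C@@H]1c1ccc(OCc2ccccc2)c(OCc2ccccc2)c1 | intermediate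
12 | (2R,3S)-5,7-bis(benzyloxy)-2-[3,4-bis(benzyloxy)phenyl]-3,4-dihydro-2H-chromen-3-yl 4-methylbenzenesulfonate | Cc1ccc(cc1)S(=O)(=O)O[C@H]1Cc2c(OCc3ccccc3)cc(OCc3ccccc3)cc2O[C@@H]1c1ccc(OCc2ccccc2)c(OCc2ccccc2)c1 | intermediate
13 | (2R,3S)-5,7-bis(benzyloxy)-2-[3,4-bis(benzyloxy)phenyl]-3,4-dihydro-2H-chromen-3-ol | O[C@H]1Cc2c(OCc3ccccc3)cc(OCc3ccccc3)cc2O[C@@H]1c1ccc(OCc2ccccc2)c(OCc2ccccc2)c1 | intermediate
14 | (2R,3S)-5,7-bis(benzyloxy)-2-[3,4-bis(benzyloxy)phenyl]-3,4-dihydro-2H-chromen-3-yl acetate | CC(=O)O[C@H]1Cc2c(OCc3ccccc3)cc(OCc3ccccc3)cc2O[C@@H]1c1ccc(OCc2ccccc2)c(OCc2ccccc2)c1 | intermediate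
15 | (1S,2S)-1-[3,4-bis(benzyloxy)phenyl]-1-{(2R,3S)-5,7-bis(benzyloxy)-2-[3,4-bis(benzyloxy)phenyl]-3-hydroxy-3,4-dihydro-2H-chromen-8-yl}-3-[2,4-bis(benzyloxy)-6-hydroxyphenyl]propan-2-yl acetate | c1ccccc1COc1cc(O)c(C[C@H](OC(C)=O)[C@@H](c2ccc(OCc3ccccc3)c(OCc3ccccc3)c2)c2c(OCc3ccccc3)cc(OCc3ccccc3)c3c2O[C@H](c2ccc(OCc4ccccc4)c(OCc4ccccc4)c2)[C@@H](O)C3)c(OCc2ccccc2)c1 | intermediate
16 | (2R,3S)-5,7-bis(benzyloxy)-2-[3,4-bis(benzyloxy)phenyl]-8-{(1S,2S)-1-[3,4-bis(benzyloxy)phenyl]-3-[2,4-bis(benzyloxy)-6-hydroxyphenyl]-2-hydroxypropyl}-3,4-dihydro-2H-chromen-3-ol | c1ccccc1COc1cc(O)c(C[C@H](O)[C@@H](c2ccc(OCc3ccccc3)c(OCc3ccccc3)c2)c2c(OCc3ccccc3)cc(OCc3ccccc3)c3c2O[C@H](c2ccc(OCc4ccccc4)c(OCc4ccccc4)c2)[C@@H](O)C3)c(OCc2ccccc2)c1 | intermediate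
17 | (2R,3S)-2-(3,4-dihydroxyphenyl)-8-[(1S,2S)-1-(3,4-dihydroxyphenyl)-2-hydroxy-3-(2,4,6-trihydroxyphenyl)propyl]-3,4-dihydro-2H-chromene-3,5,7-triol | Oc1cc(O)c(C[C@H](O)[C@@H](c2ccc(O)c(O)c2)c2c(O)cc(O)c3c2O[C@H](c2ccc(O)c(O)c2)[C@@H](O)C3)c(O)c1 | target

## Step count and risks

Total step count: 12. Longest linear sequence: 12 steps (1 → 13 → 14 → 15 → 17; both halves of the target come from 13).

Steps most likely to fail:

1. Step 7 (proposed new method). The ion pair may return only at the primary carbon, or the bridged ion may lose a proton faster than tosylate returns at C-3, so that the ring expansion does not reach completion. The fallback sets out from 10 and comes back at 13, replacing the reversible sulfonate return by an irreversible deamination with direct capture by water (known chemistry). 10 is tosylated in the cold (TsCl, pyridine, 0 °C) to 11, and the tosylate is displaced with NaN3 in DMF to give (2S,3R)-3-(azidomethyl)-4,6-bis(benzyloxy)-2-[3,4-bis(benzyloxy)phenyl]-2,3-dihydro-1-benzofuran F1. Staudinger reduction (PPh3, THF/H2O) gives [(2S,3R)-4,6-bis(benzyloxy)-2-[3,4-bis(benzyloxy)phenyl]-2,3-dihydro-1-benzofuran-3-yl]methanamine F2. Buffered nitrosation (NaNO2, AcOH/NaOAc, H2O/THF, 0 °C) forms the diazonium ion, which should lose dinitrogen with migration of the same C-3–aryl bond and take up water at C-3 anti to it (Demjanov ring expansion), giving 13 directly. Unrearranged alcohol formed alongside is 10 and re-enters the sequence.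

2. Step 10. The dioxolanylium ion may be captured by the freed upper ring A of the product or by C-6 of 13 (over-alkylation, wrong site), 13 may itself ionize under the acid, or the freed phenol may simply re-close ring C. The fallback sets out from 14 and comes back at 16, separating ring opening from C–C bond formation. Ring C of 14 is opened with a sulfur nucleophile in the absence of any arene partner (BnSH, TMSOTf cat., CH2Cl2, −40 °C) to give (1R,2S)-1-(benzylsulfanyl)-1-[3,4-bis(benzyloxy)phenyl]-3-[2,4-bis(benzyloxy)-6-hydroxyphenyl]propan-2-yl acetate F3. The freed phenol is capped (Ac2O, pyridine) to give 2-[(2S,3R)-2-acetoxy-3-(benzylsulfanyl)-3-[3,4-bis(benzyloxy)phenyl]propyl]-3,5-bis(benzyloxy)phenyl acetate F4, which can no longer re-close and has a less nucleophilic ring. Thiophilic activation (AgBF4, 13 in excess, THF/CH2Cl2, 0 °C) regenerates the same dioxolanylium ion under non-acidic conditions and should give 2-[(2S,3S)-2-acetoxy-3-[3,4-bis(benzyloxy)phenyl]-3-{(2R,3S)-5,7-bis(benzyloxy)-2-[3,4-bis(benzyloxy)phenyl]-3-hydroxy-3,4-dihydro-2H-chromen-8-yl}propyl]-3,5-bis(benzyloxy)phenyl acetate F5, the phenol acetate of 15. K2CO3 in MeOH removes both acetates and gives 16.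

3. Step 4. The di-ortho-substituted aryl carbenoid is twisted out of conjugation, so enantioinduction may be low, and insertion into the neighbouring benzyl ether may compete. The fallback sets out from 7 and comes back at 10, giving up catalyst control of absolute configuration. Achiral Rh2(OAc)4 in CH2Cl2 gives the insertion product as a racemate (8 together with its enantiomer, methyl (2R,3S)-4,6-bis(benzyloxy)-2-[3,4-bis(benzyloxy)phenyl]-2,3-dihydro-1-benzofuran-3-carboxylate F6). NaOMe in MeOH gives racemic trans ester (9 together with methyl (2R,3R)-4,6-bis(benzyloxy)-2-[3,4-bis(benzyloxy)phenyl]-2,3-dihydro-1-benzofuran-3-carboxylate F7). LiAlH4 gives the racemic alcohol (10 together with [(2R,3S)-4,6-bis(benzyloxy)-2-[3,4-bis(benzyloxy)phenyl]-2,3-dihydro-1-benzofuran-3-yl]methanol F8), from which 10 is separated by preparative chromatography on a chiral stationary phase. A regioisomeric insertion product, if present, is removed at the ester stage.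

## Further compounds

F1 | step 7 | (2S,3R)-3-(azidomethyl)-4,6-bis(benzyloxy)-2-[3,4-bis(benzyloxy)phenyl]-2,3-dihydro-1-benzofuran | [N-]=[N+]=NC[C@H]1c2c(OCc3ccccc3)cc(OCc3ccccc3)cc2O[C@@H]1c1ccc(OCc2ccccc2)c(OCc2ccccc2)c1
F2 | step 7 | [(2S,3R)-4,6-bis(benzyloxy)-2-[3,4-bis(benzyloxy)phenyl]-2,3-dihydro-1-benzofuran-3-yl]methanamine | NC[C@H]1c2c(OCc3ccccc3)cc(OCc3ccccc3)cc2O[C@@H]1c1ccc(OCc2ccccc2)c(OCc2ccccc2)c1
F3 | step 10 | (1R,2S)-1-(benzylsulfanyl)-1-[3,4-bis(benzyloxy)phenyl]-3-[2,4-bis(benzyloxy)-6-hydroxyphenyl]propan-2-yl acetate | c1ccccc1COc1cc(O)c(C[C@H](OC(C)=O)[C@H](SCc2ccccc2)c2ccc(OCc3ccccc3)c(OCc3ccccc3)c2)c(OCc2ccccc2)c1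
F4 | step 10 | 2-[(2S,3R)-2-acetoxy-3-(benzylsulfanyl)-3-[3,4-bis(benzyloxy)phenyl]propyl]-3,5-bis(benzyloxy)phenyl acetate | c1ccccc1COc1cc(OC(C)=O)c(C[C@H](OC(C)=O)[C@H](SCc2ccccc2)c2ccc(OCc3ccccc3)c(OCc3ccccc3)c2)c(OCc2ccccc2)c1
F5 | step 10 | 2-[(2S,3S)-2-acetoxy-3-[3,4-bis(benzyloxy)phenyl]-3-{(2R,3S)-5,7-bis(benzyloxy)-2-[3,4-bis(benzyloxy)phenyl]-3-hydroxy-3,4-dihydro-2H-chromen-8-yl}propyl]-3,5-bis(benzyloxy)phenyl acetate | c1ccccc1COc1cc(OC(C)=O)c(C[C@H](OC(C)=O)[C@@H](c2ccc(OCc3ccccc3)c(OCc3ccccc3)c2)c2c(OCc3ccccc3)cc(OCc3ccccc3)c3c2O[C@H](c2ccc(OCc4ccccc4)c(OCc4ccccc4)c2)[C@@H](O)C3)c(OCc2ccccc2)c1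
F6 | step 4 | methyl (2R,3S)-4,6-bis(benzyloxy)-2-[3,4-bis(benzyloxy)phenyl]-2,3-dihydro-1-benzofuran-3-carboxylate (enantiomer of 8) | COC(=O)[C@H]1c2c(OCc3ccccc3)cc(OCc3ccccc3)cc2O[C@H]1c1ccc(OCc2ccccc2)c(OCc2ccccc2)c1
F7 | step 4 | methyl (2R,3R)-4,6-bis(benzyloxy)-2-[3,4-bis(benzyloxy)phenyl]-2,3-dihydro-1-benzofuran-3-carboxylate (enantiomer of 9) | COC(=O)[C@@H]1c2c(OCc3ccccc3)cc(OCc3ccccc3)cc2O[C@H]1c1ccc(OCc2ccccc2)c(OCc2ccccc2)c1
F8 | step 4 | [(2R,3S)-4,6-bis(benzyloxy)-2-[3,4-bis(benzyloxy)phenyl]-2,3-dihydro-1-benzofuran-3-yl]methanol (enantiomer of 10) | OC[C@@H]1c2c(OCc3ccccc3)cc(OCc3ccccc3)cc2O[C@H]1c1ccc(OCc2ccccc2)c(OCc2ccccc2)c1
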